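**Plan**

- Retrosynthesis cuts C5'–C6' (sulfonyl-carbanion alkylation, then desulfonylation), then O1–C8a (intramolecular Pd aryl etherification), then C4–C4a (B-alkyl Suzuki coupling). This leaves a bromo-iodo arene, (R)-linalool and a C6'–C13' sulfone.
- Enabling feature: C2 carries O1, a methyl, the C3–C4 arm to the benzene ring and the C1'–C4' methylpentenyl arm. These are the four groups on the carbinol carbon of (R)-linalool, and as a tertiary alkoxide it has no β-hydrogen, so the dihydropyran ring can be closed at O1–C8a without touching C2.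
- Forward: the arene is made from 4-amino-3-methylphenol, joined to hydroborated linalool at the iodide, and the dihydropyran ring (the only ring formed) is closed by Pd. The E-methyl of the remaining alkene is then oxidised to C5' and brominated; sulfone alkylation, desulfonylation, C9' oxidation and desilylation finish the chain.
- The C6'–C13' sulfone is made in five steps from 4-methylpent-3-en-1-ol (oxidation, crotylboration, silylation, hydrozirconation–iodination, sulfinate displacement).
- Stereochemistry: C2 (R) comes unchanged from (R)-linalool; C8' (S) from reagent-controlled (E)-crotylboration; 3'E from the E-selective SeO2 oxidation; the C9' carbinol and C6' sulfone centres are transient.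

Key step: step 5

Remark on numbering: side-chain carbons are C1' to C13' outward from C2 (C13' is the second terminal methyl). The C9' carbinol is later oxidised and the C6' sulfone removed, so their configurations need no control.

Assumption: the (+)-α-pinene-derived crotylborane attacks the Si face of the aldehyde, as is usual for this reagent family; if the opposite sense were found, the antipodal borane would be used.

**Route**

Step 1
Reactants: 1 4-amino-3-methylphenol
Product: 2 2-methyl-4-(triisopropylsilyloxy)aniline
Conditions: TIPSCl, imidazole, DMF, 0 °C → rt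
Reagents that add atoms: triisopropylsilyl chloride, CC(C)[Si](Cl)(C(C)C)C(C)C
Why: Imidazole-promoted O-silylation should take the phenol in preference to the aniline nitrogen (any N–Si bond is lost on work-up), and the bulky TIPS aryl ether is chosen to survive aqueous phosphate, carbonate at 80 °C and mild acid, and to leave only with fluoride at the end.

Step 2
Reactants: 2 2-methyl-4-(triisopropylsilyloxy)aniline
Product: 3 2-iodo-6-methyl-4-(triisopropylsilyloxy)aniline
Conditions: NIS, MeCN, 0 °C, dark
Reagents that add atoms: N-iodosuccinimide, O=C1CCC(=O)N1I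
Why: Electrophilic aromatic iodination is steered by the amino group, whose para and one ortho position are blocked, so the only open activated site is C6, while the TIPS group shields the positions next to oxygen.

Step 3
Reactants: 3 2-iodo-6-methyl-4-(triisopropylsilyloxy)aniline
Product: 5 (4-bromo-3-iodo-5-methylphenoxy)triisopropylsilane, via arenediazonium bromide 4 (not isolated)
Conditions: t-BuONO, CuBr2, MeCN, 0 → 60 °C
Reagents that add atoms: copper(II) bromide, Br[Cu]Br; tert-butyl nitrite, CC(C)(C)ON=O (its nitrogen ends up only in 4)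
Why: Non-aqueous Sandmeyer bromination (alkyl nitrite diazotisation, copper-mediated bromine transfer to the aryl radical) should replace NH2 by Br without aqueous acid, putting bromine on the future C8a next to the iodine on the future C4a.

Step 4
Reactants: 6 (R)-(−)-linalool; 5 (4-bromo-3-iodo-5-methylphenoxy)triisopropylsilane
Product: 8 (R)-1-[2-bromo-3-methyl-5-(triisopropylsilyloxy)phenyl]-3,7-dimethyloct-6-en-3-ol, via B-alkyl-9-BBN adduct 7 (not isolated)
Conditions: 6, 9-BBN, THF, 0 °C → rt; then 5, Pd(dppf)Cl2 (5 mol %), aq K3PO4, THF–DMF, 50 °C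
Reagents that add atoms: none
Why: 9-BBN should add anti-Markovnikov to the monosubstituted vinyl group only (trisubstituted alkene and tertiary OH tolerated), and the B-alkyl Suzuki–Miyaura coupling should engage C–I far faster than the C–Br bond, which ends up flanked by two ortho substituents, with the carbinol centre not involved.

Step 5
Reactants: 8 (R)-1-[2-bromo-3-methyl-5-(triisopropylsilyloxy)phenyl]-3,7-dimethyloct-6-en-3-ol
Product: 9 (R)-2,8-dimethyl-2-(4-methylpent-3-en-1-yl)-6-(triisopropylsilyloxy)chromane
Conditions: Pd(OAc)2 (5 mol %), 2-(di-tert-butylphosphino)-1,1'-binaphthyl (7 mol %), Cs2CO3, toluene, 80 °C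
Reagents that add atoms: none
Why: Pd(0) should insert into the C–Br bond, carbonate should deliver the tertiary alkoxide to palladium to give a seven-membered oxapalladacycle, and C–O reductive elimination should then release the chroman. The closest known reaction type is the intramolecular Buchwald–Hartwig etherification of aryl halides with tertiary alcohols to give 2,2-disubstituted chromans. The six-membered dihydropyran ring closes by forming the O1–C8a bond at the aryl carbon, a reductive elimination rather than a nucleophilic ring closure. No stereocentre is created, and C2 keeps its (R) configuration because its C–O bond is never broken, unlike in acid-mediated closures through a tertiary cation. The step needs C–O reductive elimination to outrun protodebromination and β-hydride elimination; the tertiary alkoxide has no carbinol hydrogen and the bulky electron-rich phosphine accelerates reductive elimination. A Heck reaction with the remote alkene would need an eight-membered ring, and the aryl TIPS ether should be inert to carbonate in dry toluene.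

Step 6
Reactants: 9 (R)-2,8-dimethyl-2-(4-methylpent-3-en-1-yl)-6-(triisopropylsilyloxy)chromane
Product: 11 (E)-5-[(R)-2,8-dimethyl-6-(triisopropylsilyloxy)chroman-2-yl]-2-methylpent-2-en-1-ol, via enal 10 (not isolated)
Conditions: SeO2 (0.3 equiv), t-BuOOH, salicylic acid (cat.), CH2Cl2, rt; then NaBH4, MeOH, 0 °C
Reagents that add atoms: tert-butyl hydroperoxide, CC(C)(C)OO; selenium dioxide, O=[Se]=O (catalytic oxygen carrier)
Why: Selenium dioxide allylic oxidation (ene reaction then [2,3]-sigmatropic shift, t-BuOOH as reoxidant) should hydroxylate the E-methyl group of the only alkene to give the E-allylic alcohol, and borohydride should return any over-oxidised enal 10 to the same alcohol.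

Step 7
Reactants: 11 (E)-5-[(R)-2,8-dimethyl-6-(triisopropylsilyloxy)chroman-2-yl]-2-methylpent-2-en-1-ol
Product: 12 (R)-2-[(E)-5-bromo-4-methylpent-3-en-1-yl]-2,8-dimethyl-6-(triisopropylsilyloxy)chromane
Conditions: CBr4, PPh3, CH2Cl2, −20 → 0 °C
Reagents that add atoms: carbon tetrabromide, BrC(Br)(Br)Br
Why: The Appel reaction should convert the primary allylic alcohol into the bromide by SN2 displacement under neutral conditions at low temperature, without allylic transposition or loss of the E geometry.

Step 8
Reactants: 13 4-methylpent-3-en-1-ol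
Product: 14 4-methylpent-3-enal
Conditions: Dess–Martin periodinane, NaHCO3, CH2Cl2, 0 °C → rt; cold filtered solution used at once
Reagents that add atoms: none
Why: Buffered Dess–Martin oxidation should give the β,γ-unsaturated aldehyde without acid- or base-induced migration of the double bond into conjugation, provided the volatile product is used directly.

Step 9
Reactants: 14 4-methylpent-3-enal
Product: 16 (3S,4R)-3,7-dimethylocta-1,6-dien-4-ol, via diisopinocampheylborinate 15 (not isolated)
Conditions: trans-2-butene, n-BuLi, KOt-Bu, THF, −78 → −45 °C; (−)-Ipc2BOMe, −78 °C; BF3·OEt2; 14, −78 °C; then NaOH, H2O2, 0 °C → rt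
Reagents that add atoms: trans-2-butene (delivered as its (E)-crotyldiisopinocampheylborane), C/C=C/C
Why: Brown crotylboration through a closed chair transition state should give the anti adduct from the (E)-crotyl group, with the (+)-α-pinene-derived isopinocampheyl ligands directing attack to the Si face of the aldehyde, so C3 (the future C8') is set as S by reagent control under non-basic conditions at −78 °C that the labile aldehyde tolerates.

Step 10
Reactants: 16 (3S,4R)-3,7-dimethylocta-1,6-dien-4-ol
Product: 17 triethyl{[(3S,4R)-3,7-dimethylocta-1,6-dien-4-yl]oxy}silane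
Conditions: TESCl, imidazole, DMF, 0 °C → rt
Reagents that add atoms: chlorotriethylsilane, CC[Si](Cl)(CC)CC
Why: Standard silylation gives a TES ether that should survive organolithium base and sodium amalgam and later be removed by mild acid that leaves the aryl TIPS ether intact.

Step 11
Reactants: 17 triethyl{[(3S,4R)-3,7-dimethylocta-1,6-dien-4-yl]oxy}silane
Product: 19 triethyl{[(3S,4R)-1-iodo-3,7-dimethyloct-6-en-4-yl]oxy}silane, via alkylzirconocene chloride 18 (not isolated)
Conditions: Cp2Zr(H)Cl, THF, rt; then I2, 0 °C
Reagents that add atoms: iodine, II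
Why: Hydrozirconation with Schwartz reagent should place zirconium at the terminal carbon of the monosubstituted alkene only (the trisubstituted alkene is inert at room temperature), and iodinolysis of the C–Zr bond gives the primary iodide without touching the adjacent stereocentre.

Step 12
Reactants: 19 triethyl{[(3S,4R)-1-iodo-3,7-dimethyloct-6-en-4-yl]oxy}silane
Product: 20 triethyl{[(3S,4R)-3,7-dimethyl-1-(phenylsulfonyl)oct-6-en-4-yl]oxy}silane
Conditions: PhSO2Na, n-Bu4NI (cat.), DMF, 50 °C
Reagents that add atoms: sodium benzenesulfinate, [Na+].[O-]S(=O)c1ccccc1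
Why: SN2 S-alkylation of the sulfinate by an unhindered primary iodide in a dipolar aprotic solvent is a dependable route to alkyl phenyl sulfones.

Step 13
Reactants: 20 triethyl{[(3S,4R)-3,7-dimethyl-1-(phenylsulfonyl)oct-6-en-4-yl]oxy}silane; 12 (R)-2-[(E)-5-bromo-4-methylpent-3-en-1-yl]-2,8-dimethyl-6-(triisopropylsilyloxy)chromane
Product: 22 (2R)-2,8-dimethyl-2-[(3E,8S,9R)-4,8,12-trimethyl-6-(phenylsulfonyl)-9-(triethylsilyloxy)trideca-3,11-dien-1-yl]-6-(triisopropylsilyloxy)chromane (mixture of C6' epimers), via lithiated sulfone 21 (not isolated)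
Conditions: 20, n-BuLi, THF, −78 °C; then 12, DMPU, −78 → −20 °C
Reagents that add atoms: none
Why: Alkylation of the α-sulfonyl carbanion by the primary allylic bromide (SN2, alkene geometry retained) should forge C5'–C6', the new sulfonyl-bearing centre forming without control, which is harmless because it is removed in the next step.

Step 14
Reactants: 22 the C6' sulfone
Product: 23 (2R)-2,8-dimethyl-2-[(3E,8S,9R)-4,8,12-trimethyl-9-(triethylsilyloxy)trideca-3,11-dien-1-yl]-6-(triisopropylsilyloxy)chromane
Conditions: 5% Na(Hg), Na2HPO4, MeOH–THF, −20 → 0 °C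
Reagents that add atoms: none
Why: Reductive desulfonylation by electron transfer from sodium amalgam under phosphate buffering should cleave the C–S bond while leaving the isolated trisubstituted alkenes and both silyl ethers untouched.

Step 15
Reactants: 23 the bis-silyl ether
Product: 24 (3E,8S,9R)-1-[(R)-2,8-dimethyl-6-(triisopropylsilyloxy)chroman-2-yl]-4,8,12-trimethyltrideca-3,11-dien-9-ol
Conditions: PPTS (cat.), MeOH–CH2Cl2, 0 °C → rt
Reagents that add atoms: none
Why: Mild acid-catalysed methanolysis should remove the alkyl TES ether selectively, since aryl silyl ethers are stable to acid and labile only to base or fluoride.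

Step 16
Reactants: 24 the C9' alcohol
Product: 25 (6S,10E)-13-[(2R)-2,8-dimethyl-6-(triisopropylsilyloxy)chroman-2-yl]-2,6,10-trimethyltrideca-2,10-dien-5-one
Conditions: Dess–Martin periodinane, NaHCO3, CH2Cl2, 0 °C → rt
Reagents that add atoms: none
Why: Buffered Dess–Martin oxidation of the homoallylic alcohol should give the β,γ-unsaturated ketone under near-neutral conditions that neither move the C11' alkene into conjugation nor epimerise C8'.

Step 17
Reactants: 25 the TIPS-protected ketone
Product: 26 (6S,10E)-13-[(2R)-6-hydroxy-2,8-dimethylchroman-2-yl]-2,6,10-trimethyltrideca-2,10-dien-5-one (target)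
Conditions: TBAF, AcOH (1:1), THF, 0 °C
Reagents that add atoms: none
Why: Fluoride cleavage of the aryl silyl ether, buffered with acetic acid so that the medium stays near neutral, should free the phenol without enolising the ketone toward C8' or C10'.

**Compound list**

1 | 4-amino-3-methylphenol | Cc1cc(O)ccc1N | starting material
2 | 2-methyl-4-(triisopropylsilyloxy)aniline | Cc1cc(O[Si](C(C)C)(C(C)C)C(C)C)ccc1N | intermediate
3 | 2-iodo-6-methyl-4-(triisopropylsilyloxy)aniline | Cc1cc(O[Si](C(C)C)(C(C)C)C(C)C)cc(I)c1N | intermediate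
4 | 2-iodo-6-methyl-4-(triisopropylsilyloxy)benzenediazonium bromide | Cc1cc(O[Si](C(C)C)(C(C)C)C(C)C)cc(I)c1[N+]#N.[Br-] | intermediate (not isolated)
5 | (4-bromo-3-iodo-5-methylphenoxy)triisopropylsilane | Cc1cc(O[Si](C(C)C)(C(C)C)C(C)C)cc(I)c1Br | intermediate
6 | (R)-(−)-linalool | CC(C)=CCC[C@@](C)(O)C=C | starting material
7 | (S)-1-(9-borabicyclo[3.3.1]nonan-9-yl)-3,7-dimethyloct-6-en-3-ol | CC(C)=CCC[C@@](C)(O)CCB1C2CCCC1CCC2 | intermediate (not isolated)
8 | (R)-1-[2-bromo-3-methyl-5-(triisopropylsilyloxy)phenyl]-3,7-dimethyloct-6-en-3-ol | CC(C)=CCC[C@@](C)(O)CCc1cc(O[Si](C(C)C)(C(C)C)C(C)C)cc(C)c1Br | intermediate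
9 | (R)-2,8-dimethyl-2-(4-methylpent-3-en-1-yl)-6-(triisopropylsilyloxy)chromane | CC(C)=CCC[C@]1(C)CCc2cc(O[Si](C(C)C)(C(C)C)C(C)C)cc(C)c2O1 | intermediate
10 | (E)-5-[(R)-2,8-dimethyl-6-(triisopropylsilyloxy)chroman-2-yl]-2-methylpent-2-enal | O=C/C(C)=C/CC[C@]1(C)CCc2cc(O[Si](C(C)C)(C(C)C)C(C)C)cc(C)c2O1 | intermediate (not isolated)
11 | (E)-5-[(R)-2,8-dimethyl-6-(triisopropylsilyloxy)chroman-2-yl]-2-methylpent-2-en-1-ol | OC/C(C)=C/CC[C@]1(C)CCc2cc(O[Si](C(C)C)(C(C)C)C(C)C)cc(C)c2O1 | intermediate
12 | (R)-2-[(E)-5-bromo-4-methylpent-3-en-1-yl]-2,8-dimethyl-6-(triisopropylsilyloxy)chromane | BrC/C(C)=C/CC[C@]1(C)CCc2cc(O[Si](C(C)C)(C(C)C)C(C)C)cc(C)c2O1 | intermediate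
13 | 4-methylpent-3-en-1-ol | CC(C)=CCCO | starting material
14 | 4-methylpent-3-enal | CC(C)=CCC=O | intermediate
15 | (3S,4R)-3,7-dimethylocta-1,6-dien-4-yl diisopinocampheylborinate | C=C[C@H](C)[C@H](OB([C@@H]1C[C@@H]2C[C@H]([C@H]1C)C2(C)C)[C@@H]1C[C@@H]2C[C@H]([C@H]1C)C2(C)C)CC=C(C)C | intermediate (not isolated)
16 | (3S,4R)-3,7-dimethylocta-1,6-dien-4-ol | C=C[C@H](C)[C@H](O)CC=C(C)C | intermediate
17 | triethyl{[(3S,4R)-3,7-dimethylocta-1,6-dien-4-yl]oxy}silane | C=C[C@H](C)[C@H](O[Si](CC)(CC)CC)CC=C(C)C | intermediate
18 | chlorobis(cyclopentadienyl)[(3S,4R)-3,7-dimethyl-4-(triethylsilyloxy)oct-6-en-1-yl]zirconium | Cl[Zr](C1C=CC=C1)(C1C=CC=C1)CC[C@H](C)[C@H](O[Si](CC)(CC)CC)CC=C(C)C | intermediate (not isolated)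
19 | triethyl{[(3S,4R)-1-iodo-3,7-dimethyloct-6-en-4-yl]oxy}silane | ICC[C@H](C)[C@H](O[Si](CC)(CC)CC)CC=C(C)C | intermediate
20 | triethyl{[(3S,4R)-3,7-dimethyl-1-(phenylsulfonyl)oct-6-en-4-yl]oxy}silane | O=S(=O)(c1ccccc1)CC[C@H](C)[C@H](O[Si](CC)(CC)CC)CC=C(C)C | intermediate
21 | α-lithio derivative of sulfone 20 | [Li]C(S(=O)(=O)c1ccccc1)C[C@H](C)[C@H](O[Si](CC)(CC)CC)CC=C(C)C | intermediate (not isolated)
22 | (2R)-2,8-dimethyl-2-[(3E,8S,9R)-4,8,12-trimethyl-6-(phenylsulfonyl)-9-(triethylsilyloxy)trideca-3,11-dien-1-yl]-6-(triisopropylsilyloxy)chromane, C6' epimers | CC(C)=CC[C@@H](O[Si](CC)(CC)CC)[C@@H](C)CC(S(=O)(=O)c1ccccc1)C/C(C)=C/CC[C@]1(C)CCc2cc(O[Si](C(C)C)(C(C)C)C(C)C)cc(C)c2O1 | intermediate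
23 | (2R)-2,8-dimethyl-2-[(3E,8S,9R)-4,8,12-trimethyl-9-(triethylsilyloxy)trideca-3,11-dien-1-yl]-6-(triisopropylsilyloxy)chromane | CC(C)=CC[C@@H](O[Si](CC)(CC)CC)[C@@H](C)CCC/C(C)=C/CC[C@]1(C)CCc2cc(O[Si](C(C)C)(C(C)C)C(C)C)cc(C)c2O1 | intermediate
24 | (3E,8S,9R)-1-[(R)-2,8-dimethyl-6-(triisopropylsilyloxy)chroman-2-yl]-4,8,12-trimethyltrideca-3,11-dien-9-ol | CC(C)=CC[C@@H](O)[C@@H](C)CCC/C(C)=C/CC[C@]1(C)CCc2cc(O[Si](C(C)C)(C(C)C)C(C)C)cc(C)c2O1 | intermediate
25 | (6S,10E)-13-[(2R)-2,8-dimethyl-6-(triisopropylsilyloxy)chroman-2-yl]-2,6,10-trimethyltrideca-2,10-dien-5-one | CC(C)=CCC(=O)[C@@H](C)CCC/C(C)=C/CC[C@]1(C)CCc2cc(O[Si](C(C)C)(C(C)C)C(C)C)cc(C)c2O1 | intermediate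
26 | (6S,10E)-13-[(2R)-6-hydroxy-2,8-dimethylchroman-2-yl]-2,6,10-trimethyltrideca-2,10-dien-5-one (CNP0280076.1) | CC(C)=CCC(=O)[C@@H](C)CCC/C(C)=C/CC[C@]1(C)CCc2cc(O)cc(C)c2O1 | target

**Step count**

Total: 17 steps. Longest linear sequence: 12 steps (steps 1–7 and 13–17, from 4-amino-3-methylphenol); the sulfone branch (steps 8–12) joins at step 13.

**Steps most likely to fail**

(i) Step 6. The allylic oxidation may stall at partial conversion, over-oxidise, or attack the electron-rich chroman, so that little E-allylic alcohol is obtained. The fallback rebuilds the C3'=C4' alkene instead of oxidising it, setting out from 9. Catalytic OsO4 with NaIO4 and 2,6-lutidine in dioxane–water should give the diol (2S)-2-(3,4-dihydroxy-4-methylpentyl)-2,8-dimethyl-6-(triisopropylsilyloxy)chromane F1, which periodate cleaves in the same flask to the aldehyde (S)-3-[2,8-dimethyl-6-(triisopropylsilyloxy)chroman-2-yl]propanal F2. An E-selective Wittig reaction with ethyl 2-(triphenylphosphoranylidene)propanoate in toluene at 80 °C should then give ethyl (E)-5-[(R)-2,8-dimethyl-6-(triisopropylsilyloxy)chroman-2-yl]-2-methylpent-2-enoate F3. DIBAL-H reduction at −78 °C returns to the route at 11.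

(ii) Step 5. C–O reductive elimination at the doubly ortho-substituted, electron-rich arylpalladium centre may be slow enough for protodebromination to take over. The fallback keeps the O1–C8a closure and the intact C2–O bond but moves to copper, setting out from 8. Copper-catalysed halogen exchange (CuI, NaI, trans-N,N'-dimethylcyclohexane-1,2-diamine, dioxane, 110 °C) should give (R)-1-[2-iodo-3-methyl-5-(triisopropylsilyloxy)phenyl]-3,7-dimethyloct-6-en-3-ol F4. An intramolecular Ullmann etherification (CuI, 3,4,7,8-tetramethyl-1,10-phenanthroline, Cs2CO3, toluene, 110 °C) then closes the ring and returns to the route at 9.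

(iii) Step 9. The β,γ-double bond of the aldehyde may migrate into conjugation, or the volatile aldehyde may be lost, before it meets the borane; enantiomeric purity at the future C8' may also be eroded. The fallback avoids handling the free aldehyde and sets out from 13. An iridium-catalysed transfer-hydrogenative anti-crotylation of the primary alcohol with but-3-en-2-yl acetate (cyclometallated Ir–SEGPHOS catalyst of the enantiomer matched to the (3S,4R) series, Cs2CO3, THF, 90 °C) generates the aldehyde only transiently and should deliver the dienol directly, returning to the route at 16. No new compound is made.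

Further compounds
F1 | step 6 | (2S)-2-(3,4-dihydroxy-4-methylpentyl)-2,8-dimethyl-6-(triisopropylsilyloxy)chromane (C3' epimers) | CC(C)(O)C(O)CC[C@]1(C)CCc2cc(O[Si](C(C)C)(C(C)C)C(C)C)cc(C)c2O1
F2 | step 6 | (S)-3-[2,8-dimethyl-6-(triisopropylsilyloxy)chroman-2-yl]propanal | O=CCC[C@]1(C)CCc2cc(O[Si](C(C)C)(C(C)C)C(C)C)cc(C)c2O1
F3 | step 6 | ethyl (E)-5-[(R)-2,8-dimethyl-6-(triisopropylsilyloxy)chroman-2-yl]-2-methylpent-2-enoate | CCOC(=O)/C(C)=C/CC[C@]1(C)CCc2cc(O[Si](C(C)C)(C(C)C)C(C)C)cc(C)c2O1
F4 | step 5 | (R)-1-[2-iodo-3-methyl-5-(triisopropylsilyloxy)phenyl]-3,7-dimethyloct-6-en-3-ol | CC(C)=CCC[C@@](C)(O)CCc1cc(O[Si](C(C)C)(C(C)C)C(C)C)cc(C)c1I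
F0 | step 9 | none | none
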